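**Retrosynthetic overview**
1. C9–C10: late Negishi sp3–sp2 coupling of peroxylactone iodide 17 with dienyl iodide 25, so the diene never meets ozone or a cation.
2. C6 quaternary peroxy centre: axial methyl transfer from AlMe3 to the cyclic peroxycarbenium ion of methoxy peroxyketal 16 (new reaction).
3. Ring B (1,2-dioxane) is closed second, by ozonolysis in MeOH and intramolecular oxa-Michael addition onto ring A (butenolide), which is made first by Z-olefination/lactonisation.
4. C6–C7: electrochemical Ni-catalysed cross-electrophile coupling of vinyl bromide 6 with (S)-3-bromo-2-methylpropan-1-ol 7 (C8 bought) unites the two chiral-pool fragments.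
5. C4: from (S)-lactic acid by dioxolanone alkylation (self-regeneration of the stereocentre); C3 and C6 then follow from C4.

Assumption: the target's numbering is used for locants in the text (C1 lactone carbonyl, C3 and C6 peroxide carbons, C4 lactone C–O carbon, C8 side-chain methine, C14 benzylic CH2); the SMILES is read as 3R,4R,6R,8S,10E,12E.

**Step 1**
Reactants: 1 (S)-lactic acid; 2 pivalaldehyde
Product: 3 (2S,5S)-2-tert-butyl-5-methyl-1,3-dioxolan-4-one
Conditions: TsOH (cat.), H2SO4 (cat.), pentane, reflux (Dean–Stark); recrystallise at −78 °C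
Reagents that add atoms: none
Why: Acid-catalysed acetalisation of the α-hydroxy acid (Seebach dioxolanone), in which the lactate centre sets the acetal carbon cis under thermodynamic control and crystallisation removes the minor trans isomer.

**Step 2**
Reactants: 3 (2S,5S)-2-tert-butyl-5-methyl-1,3-dioxolan-4-one; 4 2,3-dibromopropene
Product: 6 (2S,5R)-5-(2-bromoprop-2-en-1-yl)-2-tert-butyl-5-methyl-1,3-dioxolan-4-one, via lithium enolate 5 (not isolated)
Conditions: LDA, THF, −78 °C; then 4, −78 → −30 °C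
Reagents that add atoms: none
Why: Enolate alkylation with self-regeneration of the stereocentre: the planar enolate attacks the allylic bromide (SN2) on the face opposite the tert-butyl group, so the C4 quaternary centre is fixed by the acetal centre that lactic acid had set.

**Step 3**
Reactants: 6 (2S,5R)-5-(2-bromoprop-2-en-1-yl)-2-tert-butyl-5-methyl-1,3-dioxolan-4-one; 7 (S)-3-bromo-2-methylpropan-1-ol
Product: 8 (2S,5R)-2-tert-butyl-5-[(4R)-5-hydroxy-4-methyl-2-methylidenepentyl]-5-methyl-1,3-dioxolan-4-one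
Conditions: NiBr2·dme (10 mol%), 4,4′-di-tert-butyl-2,2′-bipyridine (10 mol%), NaI (0.25 equiv), DMA, undivided cell, Zn anode, Ni-foam cathode, constant current (about 2.2 F/mol), rt
Reagents that add atoms: none
Why: Nickel-catalysed electroreductive cross-electrophile coupling, in which cathodically formed zerovalent nickel inserts into the vinyl C–Br bond, the primary alkyl bromide enters as a radical and reductive elimination forms C6–C7; the bought C8 centre is not touched and the free hydroxyl is tolerated.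

**Step 4**
Reactants: 8 (2S,5R)-2-tert-butyl-5-[(4R)-5-hydroxy-4-methyl-2-methylidenepentyl]-5-methyl-1,3-dioxolan-4-one
Product: 9 (2S,5R)-2-tert-butyl-5-[(4R)-5-iodo-4-methyl-2-methylidenepentyl]-5-methyl-1,3-dioxolan-4-one
Conditions: I2, PPh3, imidazole, CH2Cl2, 0 °C
Reagents that add atoms: iodine, II
Why: Appel iodination (SN2 at a non-stereogenic primary carbon) installs a non-participating handle for the final coupling.

**Step 5**
Reactants: 9 (2S,5R)-2-tert-butyl-5-[(4R)-5-iodo-4-methyl-2-methylidenepentyl]-5-methyl-1,3-dioxolan-4-one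
Product: 10 (2S,4RS,5R)-2-tert-butyl-5-[(4R)-5-iodo-4-methyl-2-methylidenepentyl]-5-methyl-1,3-dioxolan-4-ol
Conditions: DIBAL-H (1.2 equiv), CH2Cl2, −78 °C; Rochelle salt work-up
Reagents that add atoms: none
Why: Partial reduction of the lactone-type carbonyl with DIBAL-H stops at the lactol at low temperature, and the lactol epimers are of no consequence.

**Step 6**
Reactants: 10 (2S,4RS,5R)-2-tert-butyl-5-[(4R)-5-iodo-4-methyl-2-methylidenepentyl]-5-methyl-1,3-dioxolan-4-ol; 11 methyl 2-[bis(2,2,2-trifluoroethoxy)phosphoryl]acetate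
Product: 14 (5R)-5-[(4R)-5-iodo-4-methyl-2-methylidenepentyl]-5-methylfuran-2(5H)-one, via hydroxy aldehyde 12 (not isolated), via Z-enoate 13 (not isolated)
Conditions: 11 (2.5 equiv), KHMDS (2.4 equiv), 18-crown-6, THF, −78 → 0 °C; aq. NH4Cl
Reagents that add atoms: none
Why: Still–Gennari (Z-selective Horner–Wadsworth–Emmons) olefination of the hydroxy aldehyde released from the lactol, after which the tertiary alkoxide lactonises onto the Z-ester to close ring A; excess reagent scavenges the liberated pivalaldehyde and C4 is untouched.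

**Step 7**
Reactants: 14 (5R)-5-[(4R)-5-iodo-4-methyl-2-methylidenepentyl]-5-methylfuran-2(5H)-one
Product: 16 (1R,4RS,6R)-4-[(2R)-3-iodo-2-methylpropyl]-4-methoxy-6-methyl-2,3,7-trioxabicyclo[4.3.0]nonan-8-one, via hydroperoxy ketal 15 (not isolated)
Conditions: O3, CH2Cl2/MeOH (3:1), −78 °C (Sudan Red 7B end point); N2 purge, concentrate cold; then Et2NH (0.3 equiv), CF3CH2OH, 0 °C → rt
Reagents that add atoms: ozone, [O-][O+]=O; methanol, CO
Why: Chemoselective ozonolysis of the electron-rich 1,1-disubstituted alkene in methanol gives the α-methoxy hydroperoxide (Criegee carbonyl oxide trapped by MeOH), which closes ring B by intramolecular oxa-Michael addition on the only butenolide face its C5 tether can reach, so C3 is set cis-fused by C4 while C6 remains an anomeric mixture that step 8 erases.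

**Step 8**
Reactants: 16 (1R,4RS,6R)-4-[(2R)-3-iodo-2-methylpropyl]-4-methoxy-6-methyl-2,3,7-trioxabicyclo[4.3.0]nonan-8-one
Product: 17 (1R,4R,6R)-4-[(2R)-3-iodo-2-methylpropyl]-4,6-dimethyl-2,3,7-trioxabicyclo[4.3.0]nonan-8-one
Conditions: AlMe3 (3.0 equiv), TMSOTf (0.2 equiv), CH2Cl2, −78 → −40 °C; Rochelle salt work-up
Reagents that add atoms: trimethylaluminium, C[Al](C)C
Why: Proposed new method: TMSOTf ionises the exocyclic methoxy group to a cyclic peroxycarbenium ion whose half-chair keeps the lactone oxygen pseudoaxial and the C4 methyl and C2 pseudoequatorial, and AlMe3 transfers methyl along the axial, chair-forming trajectory cis to the lactone oxygen, so both anomers converge on the C6 quaternary centre with the side chain equatorial; the closest known reactions are Lewis-acid-mediated allylation and Mukaiyama-type additions to peroxycarbenium ions of peroxyketals and the AlMe3 methylation of cyclic ketals and glycosyl donors, neither of which has been shown for a methyl nucleophile on a peroxyketal.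

**Step 9**
Reactants: 18 phenylacetaldehyde; 19 2-(triphenylphosphoranylidene)propanal
Product: 20 (2E)-2-methyl-4-phenylbut-2-enal
Conditions: toluene, 80 °C
Reagents that add atoms: none
Why: Wittig olefination with a formyl-stabilised ylide gives the (E)-trisubstituted enal that carries C11–C14.

**Step 10**
Reactants: 20 (2E)-2-methyl-4-phenylbut-2-enal
Product: 21 [(2E)-5,5-dibromo-3-methylpenta-2,4-dien-1-yl]benzene
Conditions: CBr4, PPh3, Zn dust, CH2Cl2, 0 °C → rt
Reagents that add atoms: carbon tetrabromide, BrC(Br)(Br)Br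
Why: Corey–Fuchs (Ramirez) dibromo-olefination of the aldehyde, which leaves the existing E-alkene alone.

**Step 11**
Reactants: 21 [(2E)-5,5-dibromo-3-methylpenta-2,4-dien-1-yl]benzene
Product: 23 [(2E)-3-methylhex-2-en-4-yn-1-yl]benzene, via lithium acetylide 22 (not isolated)
Conditions: n-BuLi (2.1 equiv), THF, −78 °C; then MeI, −78 °C → rt
Reagents that add atoms: iodomethane, CI
Why: Second stage of the Corey–Fuchs alkyne synthesis (Br/Li exchange and rearrangement to the lithium acetylide) followed by C-methylation with MeI.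

**Step 12**
Reactants: 23 [(2E)-3-methylhex-2-en-4-yn-1-yl]benzene
Product: 25 [(2E,4E)-5-iodo-3-methylhexa-2,4-dien-1-yl]benzene, via alkenylzirconocene 24 (not isolated)
Conditions: Cp2Zr(H)Cl (1.5 equiv), THF, 40 °C; then I2, 0 °C
Reagents that add atoms: iodine, II
Why: Syn hydrozirconation with Schwartz's reagent places zirconium on the less hindered, methyl-bearing alkyne carbon (thermodynamic regioisomer), and iodinolysis with retention gives the (E)-alkenyl iodide.

**Step 13**
Reactants: 17 (1R,4R,6R)-4-[(2R)-3-iodo-2-methylpropyl]-4,6-dimethyl-2,3,7-trioxabicyclo[4.3.0]nonan-8-one; 25 [(2E,4E)-5-iodo-3-methylhexa-2,4-dien-1-yl]benzene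
Product: 27 (1R,4R,6R)-4,6-dimethyl-4-[(2S,4E,6E)-2,4,6-trimethyl-8-phenylocta-4,6-dien-1-yl]-2,3,7-trioxabicyclo[4.3.0]nonan-8-one, via alkylzinc iodide 26 (not isolated)
Conditions: Zn dust (TMSCl-activated), LiCl, THF, 25 °C; then 25, PdCl2(dppf) (5 mol%), THF, 25 °C
Reagents that add atoms: none
Why: Negishi cross-coupling, in which zinc inserts into the primary C–I bond and the alkylzinc couples with the alkenyl iodide with retention of alkene geometry under neutral conditions; no stereocentre is affected and the neutral medium is chosen to spare the peroxide and lactone.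

**Compound list**
1 | (S)-lactic acid | C[C@H](O)C(=O)O | starting material
2 | pivalaldehyde | CC(C)(C)C=O | starting material
3 | (2S,5S)-2-tert-butyl-5-methyl-1,3-dioxolan-4-one | C[C@@H]1O[C@H](C(C)(C)C)OC1=O | intermediate
4 | 2,3-dibromopropene | C=C(Br)CBr | starting material
5 | lithium (2S)-2-tert-butyl-5-methyl-1,3-dioxol-4-olate (lithium enolate) | CC1=C(O[Li])O[C@@H](C(C)(C)C)O1 | intermediate
6 | (2S,5R)-5-(2-bromoprop-2-en-1-yl)-2-tert-butyl-5-methyl-1,3-dioxolan-4-one | C[C@]1(CC(Br)=C)O[C@H](C(C)(C)C)OC1=O | intermediate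
7 | (S)-3-bromo-2-methylpropan-1-ol | OC[C@H](C)CBr | starting material
8 | (2S,5R)-2-tert-butyl-5-[(4R)-5-hydroxy-4-methyl-2-methylidenepentyl]-5-methyl-1,3-dioxolan-4-one | C[C@]1(CC(=C)C[C@@H](C)CO)O[C@H](C(C)(C)C)OC1=O | intermediate
9 | (2S,5R)-2-tert-butyl-5-[(4R)-5-iodo-4-methyl-2-methylidenepentyl]-5-methyl-1,3-dioxolan-4-one | C[C@]1(CC(=C)C[C@@H](C)CI)O[C@H](C(C)(C)C)OC1=O | intermediate
10 | (2S,4RS,5R)-2-tert-butyl-5-[(4R)-5-iodo-4-methyl-2-methylidenepentyl]-5-methyl-1,3-dioxolan-4-ol (lactol, epimers at C4 of the dioxolane) | C[C@]1(CC(=C)C[C@@H](C)CI)O[C@H](C(C)(C)C)OC1O | intermediate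
11 | methyl 2-[bis(2,2,2-trifluoroethoxy)phosphoryl]acetate | COC(=O)CP(=O)(OCC(F)(F)F)OCC(F)(F)F | starting material
12 | (2R,6R)-2-hydroxy-7-iodo-2,6-dimethyl-4-methylideneheptanal | C[C@](O)(C=O)CC(=C)C[C@@H](C)CI | intermediate
13 | methyl (2Z,4R,8R)-4-hydroxy-9-iodo-4,8-dimethyl-6-methylidenenon-2-enoate (formed as its potassium alkoxide) | COC(=O)/C=C\[C@](C)(O)CC(=C)C[C@@H](C)CI | intermediate
14 | (5R)-5-[(4R)-5-iodo-4-methyl-2-methylidenepentyl]-5-methylfuran-2(5H)-one | C[C@]1(CC(=C)C[C@@H](C)CI)OC(=O)C=C1 | intermediate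
15 | (5R)-5-[(2RS,4R)-2-hydroperoxy-5-iodo-2-methoxy-4-methylpentyl]-5-methylfuran-2(5H)-one | C[C@]1(CC(OC)(OO)C[C@@H](C)CI)OC(=O)C=C1 | intermediate
16 | (1R,4RS,6R)-4-[(2R)-3-iodo-2-methylpropyl]-4-methoxy-6-methyl-2,3,7-trioxabicyclo[4.3.0]nonan-8-one (cis-fused, anomeric mixture at C4 of the bicycle = C6) | IC[C@H](C)CC1(OC)C[C@@]2(C)OC(=O)C[C@H]2OO1 | intermediate
17 | (1R,4R,6R)-4-[(2R)-3-iodo-2-methylpropyl]-4,6-dimethyl-2,3,7-trioxabicyclo[4.3.0]nonan-8-one | IC[C@H](C)C[C@]1(C)C[C@@]2(C)OC(=O)C[C@H]2OO1 | intermediate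
18 | phenylacetaldehyde | O=CCc1ccccc1 | starting material
19 | 2-(triphenylphosphoranylidene)propanal | CC(C=O)=P(c1ccccc1)(c1ccccc1)c1ccccc1 | starting material
20 | (2E)-2-methyl-4-phenylbut-2-enal | O=C/C(C)=C/Cc1ccccc1 | intermediate
21 | [(2E)-5,5-dibromo-3-methylpenta-2,4-dien-1-yl]benzene | BrC(Br)=C/C(C)=C/Cc1ccccc1 | intermediate
22 | lithium (3E)-3-methyl-5-phenylpent-3-en-1-yn-1-ide | [Li]C#C/C(C)=C/Cc1ccccc1 | intermediate
23 | [(2E)-3-methylhex-2-en-4-yn-1-yl]benzene | CC#C/C(C)=C/Cc1ccccc1 | intermediate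
24 | Cp2Zr(Cl)[(2E,4E)-4-methyl-6-phenylhexa-2,4-dien-2-yl] (alkenylzirconocene chloride) | C/C(=C\C(C)=C\Cc1ccccc1)[Zr](Cl)(C1C=CC=C1)C1C=CC=C1 | intermediate
25 | [(2E,4E)-5-iodo-3-methylhexa-2,4-dien-1-yl]benzene | I/C(C)=C/C(C)=C/Cc1ccccc1 | intermediate
26 | iodo{(2R)-3-[(1R,4R,6R)-4,6-dimethyl-8-oxo-2,3,7-trioxabicyclo[4.3.0]nonan-4-yl]-2-methylpropyl}zinc | I[Zn]C[C@H](C)C[C@]1(C)C[C@@]2(C)OC(=O)C[C@H]2OO1 | intermediate
27 | (1R,4R,6R)-4,6-dimethyl-4-[(2S,4E,6E)-2,4,6-trimethyl-8-phenylocta-4,6-dien-1-yl]-2,3,7-trioxabicyclo[4.3.0]nonan-8-one | CC(=C\Cc1ccccc1)/C=C(\C)C[C@H](C)C[C@]1(C)C[C@@]2(C)OC(=O)C[C@H]2OO1 | target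

**Step count**
Total steps: 13. Longest linear sequence: 9 (steps 1–8 and 13); the dienyl iodide branch is steps 9–12.

**Three steps most likely to fail**

Step 8 (the new methylation). The Lewis acid may instead open the ring at the peroxide oxygen, trigger Hock-type fragmentation, or AlMe3 may reduce the O–O bond. The fallback uses known chemistry, sets out from 14 and comes back at 17, bypassing steps 7 and 8. Mukaiyama–Isayama hydroperoxysilylation of the 1,1-disubstituted alkene of 14 (Co(thd)2, O2, Et3SiH, ClCH2CH2Cl, rt) gives the silyl peroxide (5R)-5-[(2RS,4R)-5-iodo-2,4-dimethyl-2-(triethylsilylperoxy)pentyl]-5-methylfuran-2(5H)-one F4. Desilylation with TBAF in THF releases the peroxide anion, which closes ring B by oxa-Michael addition. This gives 17 together with its C6 epimer (1R,4S,6R)-4-[(2R)-3-iodo-2-methylpropyl]-4,6-dimethyl-2,3,7-trioxabicyclo[4.3.0]nonan-8-one F5 in a ratio near 1:1, and the two are separated by chromatography. The price is the loss of C6 control.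

Step 13 (zinc insertion and zerovalent palladium in the presence of the O–O bond). Zinc metal or the alkylzinc may reduce or attack the peroxide. The fallback reverses the polarity, sets out from 17 (with 23 from the side branch) and comes back at 27. Hydroboration of enyne 23 with 9-BBN-H (THF, 0 °C → rt) gives the alkenylborane 9-[(2Z,4E)-4-methyl-6-phenylhexa-2,4-dien-2-yl]-9-borabicyclo[3.3.1]nonane F6. This is coupled with alkyl iodide 17 as the electrophile in an alkyl–alkenyl Suzuki–Miyaura reaction (Pd(OAc)2, PCy3, K3PO4·H2O, THF, rt) to give 27, so no zinc metal or organozinc touches the peroxide.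

Step 3 (electrochemical coupling). The hindered 2-bromoalkene may homocouple or be hydrodehalogenated, and the alkyl radical may dimerise. The fallback replaces the reductive coupling by a preformed organometallic, sets out from 7 and comes back at 8. Silylation of 7 (TBSCl, imidazole, CH2Cl2) gives (S)-(3-bromo-2-methylpropoxy)(tert-butyl)dimethylsilane F1. Zinc insertion (Zn, LiCl, THF, 50 °C) gives bromo[(2S)-3-{[tert-butyl(dimethyl)silyl]oxy}-2-methylpropyl]zinc F2. Negishi coupling of F2 with 6 (Pd(OAc)2, SPhos, THF, rt) gives (2S,5R)-2-tert-butyl-5-[(4R)-5-{[tert-butyl(dimethyl)silyl]oxy}-4-methyl-2-methylidenepentyl]-5-methyl-1,3-dioxolan-4-one F3, and TBAF in THF returns 8.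

**Further compounds**
F1 | step 3 | (S)-(3-bromo-2-methylpropoxy)(tert-butyl)dimethylsilane | CC(C)(C)[Si](C)(C)OC[C@H](C)CBr
F2 | step 3 | bromo[(2S)-3-{[tert-butyl(dimethyl)silyl]oxy}-2-methylpropyl]zinc | CC(C)(C)[Si](C)(C)OC[C@H](C)C[Zn]Br
F3 | step 3 | (2S,5R)-2-tert-butyl-5-[(4R)-5-{[tert-butyl(dimethyl)silyl]oxy}-4-methyl-2-methylidenepentyl]-5-methyl-1,3-dioxolan-4-one | C[C@]1(CC(=C)C[C@@H](C)CO[Si](C)(C)C(C)(C)C)O[C@H](C(C)(C)C)OC1=O
F4 | step 8 | (5R)-5-[(2RS,4R)-5-iodo-2,4-dimethyl-2-(triethylsilylperoxy)pentyl]-5-methylfuran-2(5H)-one | C[C@]1(CC(C)(OO[Si](CC)(CC)CC)C[C@@H](C)CI)OC(=O)C=C1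
F5 | step 8 | (1R,4S,6R)-4-[(2R)-3-iodo-2-methylpropyl]-4,6-dimethyl-2,3,7-trioxabicyclo[4.3.0]nonan-8-one | IC[C@H](C)C[C@@]1(C)C[C@@]2(C)OC(=O)C[C@H]2OO1
F6 | step 13 | 9-[(2Z,4E)-4-methyl-6-phenylhexa-2,4-dien-2-yl]-9-borabicyclo[3.3.1]nonane | C/C(=C\C(C)=C\Cc1ccccc1)B1C2CCCC1CCC2
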